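The C11 benzoate and the C2 acid are folded back into a δ-lactone. Ring C is opened at C12–C13 and its four-carbon unit removed at C13–C14. The lactone oxygen is taken out between C2 and C11. C9–C10, C1–C2 and C2–C11 are then cut together to an acyclic 1,7-enyne, which is cut at C8–C9. Its C3–C8 chain is a ring-opened dimethylated carvone.
Enabling feature: the C2 carboxyl carbon and the oxygen on C11 stand 1,5 along C2–C1–C10–C9–C11, so both derive from one ketone. That ketone is C2 of a cyclopentanone C10–C1–C2–C11–C9 fused to ring B (C5–C6–C7–C8–C9–C10) at C9–C10. Its enone is the [2+2+1] adduct of the C10=C1 alkene, the C9≡C11 alkyne and CO.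
Forward order: chain (steps 1–14), ring B and the cyclopentenone together (step 15), ring expansion to the lactone (step 18), ring C (step 24), lactone opening and acylations (steps 25–29).
Stereochemistry: C5 comes from (S)-carvone. C7 follows from C5 (face-selective 1,2-reduction, then suprafacial 1,3-transposition), C8 from C7 (chelate-controlled alkynylation) and C10 from C5 (chair-like cyclisation). C9 is set by hydroxyl-directed hydrogenation, C11 by equilibration and retentive migration, and C13 by dienolate geometry within the C11 tether.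

Key step: step 15

Remark: C1–C20 are the 2,3-seco-pimarane labels of the target and are used for all intermediates; α is the ring face of H5 and H9, β that of C20; the C14 carbinol centre of 29 is left undefined because step 23 removes it.

Step 1
Reactants: 1 (S)-(+)-carvone
Product: 2 trans-6-methylcarvone
Conditions: LiN(iPr)2, THF, −78 °C; MeI, −78 → 0 °C
Reagents that add atoms: iodomethane, CI
Why: Kinetic alkylation of the cross-conjugated enolate takes place at the only α′ carbon (the future C4), mainly anti to the neighbouring isopropenyl group, and this new centre is erased in step 2.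

Step 2
Reactants: 2 trans-6-methylcarvone
Product: 3 6,6-dimethylcarvone
Conditions: LiN(iPr)2, THF, −78 °C; MeI, −78 °C → rt
Reagents that add atoms: iodomethane, CI
Why: A second kinetic enolate alkylation at the same carbon completes the gem-dimethyl group of C4 and leaves the carvone stereocentre, the future C5, untouched.

Step 3
Reactants: 3 6,6-dimethylcarvone
Product: 4 cis-allylic alcohol
Conditions: NaBH4, CeCl3·7H2O, MeOH, −20 °C
Reagents that add atoms: none
Why: In this Luche 1,2-reduction hydride reaches the carbonyl carbon from the face opposite the isopropenyl group (the other face is also screened by the axial methyl of the CMe2 group), so the hydroxyl ends up cis to the isopropenyl group.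

Step 4
Reactants: 4 cis-allylic alcohol
Product: 5 transposed cis-allylic alcohol
Conditions: O3ReOSiPh3 (cat.), Et2O, −40 → 0 °C
Reagents that add atoms: none
Why: In this rhenium-oxo-catalysed 1,3-transposition of an allylic alcohol the perrhenate ester shifts suprafacially ([3,3]), so oxygen arrives at the future C7 on the same ring face, cis to the isopropenyl group as the C5/C7 pair of the target requires, and leaving the neopentyl position beside CMe2 drives the equilibrium.

Step 5
Reactants: 5 transposed cis-allylic alcohol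
Product: 6 syn-epoxy alcohol
Conditions: VO(acac)2 (cat.), t-BuOOH, toluene, 0 °C → rt
Reagents that add atoms: tert-butyl hydroperoxide, CC(C)(C)OO
Why: The hydroxyl-directed vanadium-catalysed epoxidation touches only the allylic alkene and spares the isopropenyl group, and its two new centres (oxirane syn to OH) disappear in step 7.

Step 6
Reactants: 6 syn-epoxy alcohol
Product: 7 epoxy PMB ether
Conditions: NaH, 4-MeOC6H4CH2Cl, Bu4NI (cat.), THF–DMF, 0 °C → rt
Reagents that add atoms: 4-methoxybenzyl chloride, COc1ccc(CCl)cc1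
Why: This Williamson etherification is safe because the syn alkoxide cannot reach the back side of the oxirane (no Payne rearrangement), and the benzyl-type ether on O7 is the chelating group needed in step 13.

Step 7
Reactants: 7 epoxy PMB ether
Product: 8 keto aldehyde
Conditions: H5IO6, THF–H2O, 0 °C → rt
Reagents that add atoms: water, O
Why: Periodic acid hydrolyses the epoxide and cleaves the resulting glycol (Malaprade-type cleavage), which opens the ring between the future C3 and C8 whichever oxirane carbon water attacks, while the C7 ether and the 1,1-disubstituted alkene are inert.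

Step 8
Reactants: 8 keto aldehyde
Product: 9 keto acid
Conditions: NaClO2, NaH2PO4, 2-methylbut-2-ene, t-BuOH–H2O, 0 °C → rt
Reagents that add atoms: sodium chlorite, [Na+].[O-]Cl=O
Why: The Pinnick oxidation converts only the aldehyde (C3), the scavenger protects the alkene and the PMB ring from hypochlorous acid, and the buffer keeps C7, now α to a ketone, from epimerising.

Step 9
Reactants: 9 keto acid
Product: 10 tert-butyl keto ester
Conditions: t-BuOC(=NH)CCl3, CH2Cl2–cyclohexane, rt
Reagents that add atoms: tert-butyl 2,2,2-trichloroacetimidate, CC(C)(C)OC(=N)C(Cl)(Cl)Cl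
Why: Esterification by O-alkylation with the tert-butyl cation released from the imidate avoids any attack at the neopentyl carbonyl carbon and runs near neutrality, so C7 is not endangered.

Step 10
Reactants: 10 tert-butyl keto ester
Product: 11 triethylsilyl enol ether
Conditions: LiN(iPr)2, THF, −78 °C; Et3SiCl, −78 → 0 °C
Reagents that add atoms: chlorotriethylsilane, CC[Si](Cl)(CC)CC
Why: Kinetic enolisation removes a proton from the methyl group (C14) and not the hindered alkoxy-bearing C7–H, the ester has no α-hydrogen, and O-silylation fixes the terminal enol ether.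

Step 11
Reactants: 11 triethylsilyl enol ether
Product: 12 α-silyloxy ketone
Conditions: mCPBA, NaHCO3, CH2Cl2, −20 °C
Reagents that add atoms: 3-chloroperbenzoic acid, O=C(OO)c1cccc(Cl)c1
Why: In this Rubottom oxidation the electron-rich enol ether is epoxidised far faster than the hindered isopropenyl group and the silyl group migrates to the new oxygen, which delivers C14 directly as CH2OSiEt3.

Step 12
Reactants: 13 propargyl alcohol
Product: 14 4-methoxybenzyl propargyl ether
Conditions: NaH, 4-MeOC6H4CH2Cl, Bu4NI (cat.), THF, 0 °C → rt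
Reagents that add atoms: 4-methoxybenzyl chloride, COc1ccc(CCl)cc1
Why: This Williamson etherification of a primary alkoxide supplies C9, C11 and C12 with O12 masked.

Step 13
Reactants: 12 α-silyloxy ketone; 14 4-methoxybenzyl propargyl ether
Product: 16 tertiary propargylic alcohol, via alkynylmagnesium bromide 15 (not isolated)
Conditions: 14, EtMgBr, THF, 0 °C → rt; then 12, THF, −78 → −20 °C; aq NH4Cl
Reagents that add atoms: none
Why: In this chelation-controlled Grignard addition (Cram chelate model) magnesium bridges the C8 carbonyl and the O7 benzyl-type ether while the silyl ether on O14 does not compete, and the slim alkynyl group attacks anti to the C6 chain, which sets C8 with O7 and O8 syn along C6–C7–C8–C9, the trans-diaxial pair of ring B.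

Step 14
Reactants: 16 tertiary propargylic alcohol
Product: 17 1,7-enyne
Conditions: Et3SiOTf, 2,6-lutidine, CH2Cl2, 0 °C
Reagents that add atoms: triethylsilyl trifluoromethanesulfonate, CC[Si](CC)(CC)OS(=O)(=O)C(F)(F)F
Why: Silylation of the tertiary alcohol with the silyl triflate caps O8, and because O8 and O14 then carry the same group any silyl migration between them in step 13 is without consequence.

Step 15
Reactants: 17 1,7-enyne
Product: 19 ring B-fused cyclopentenone, via dicobalt hexacarbonyl alkyne complex 18 (not isolated)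
Conditions: Co2(CO)8 (1.1 equiv), toluene, rt; then n-BuSMe, 80 °C
Reagents that add atoms: dicobalt octacarbonyl (supplies C2 and its oxygen as CO), [Co].[Co].[C-]#[O+].[C-]#[O+].[C-]#[O+].[C-]#[O+].[C-]#[O+].[C-]#[O+].[C-]#[O+].[C-]#[O+]
Why: This is an intramolecular Pauson–Khand [2+2+1] reaction, closest in type to the cyclisation of 1,7-enynes with 1,1-disubstituted alkenes to hydrindenones that carry a quaternary ring-fusion carbon: Co2(CO)8 binds the C9≡C11 alkyne as 18, loss of CO (aided by the sulfide) lets the C10=C1 alkene coordinate and insert into the Co–C9 bond, CO inserts into the Co–C1 bond and reductive elimination joins C2 to C11. Ring B (C5–C6–C7–C8–C9–C10) closes in the insertion step in the exo mode, C10 bonding to C9 with C1 left outside the six-membered ring, and the cyclopentenone (C10–C1–C2–C11–C9) closes in the reductive elimination. The only new stereocentre, C10, is controlled by C5: the forming ring B adopts a chair with the very large CMe2CO2tBu arm equatorial, and since C1 must lie almost in the plane of the C9=C11 bond (equatorial), C20 is forced axial on the β face, so C1 ends up anti to the C5 arm. The step needs this diastereoselectivity and a clean intramolecular course; the size of the C5 arm secures the first. The second is secured by the fully substituted C8, which compresses the C7–C8–C9 angle and holds alkyne and alkene together, and by the absence of any second alkene, the butenoyl unit of ring C being added only in step 22. Regiochemistry is fixed by the tether.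

Step 16
Reactants: 19 ring B-fused cyclopentenone
Product: 20 enone diol
Conditions: DDQ, CH2Cl2–pH 7 buffer, 0 °C
Reagents that add atoms: none
Why: Oxidative PMB cleavage by DDQ (hydride abstraction, then hydrolysis of the oxocarbenium ions) removes both benzyl-type ethers under buffered conditions that spare the silyl ethers and the electron-poor enone, and it frees the two hydroxyls that steer step 17.

Step 17
Reactants: 20 enone diol
Product: 22 trans-hydrindanone diol, via C11 epimer 21 (not isolated)
Conditions: H2 (50 bar), [Ir(cod)(PCy3)(py)]PF6 (cat.), CH2Cl2, rt; then DBU (cat.), CH2Cl2, rt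
Reagents that add atoms: none
Why: In this hydroxyl-directed homogeneous hydrogenation followed by base equilibration the cationic iridium hydride is held on the α face by the allylic C12 hydroxyl and the axial 7α-hydroxyl while the β face of C9=C11 is walled off by the axial C20 methyl and the 8β-silyloxy group, so both hydrogens enter from α (9α-H, trans to C20), and DBU then epimerises the enolisable C11 of 21 to the less strained isomer with C12 trans to C8 (11β-H).

Step 18
Reactants: 22 trans-hydrindanone diol
Product: 23 δ-lactone diol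
Conditions: mCPBA, NaHCO3, CH2Cl2, rt
Reagents that add atoms: 3-chloroperbenzoic acid, O=C(OO)c1cccc(Cl)c1
Why: In the Baeyer–Villiger oxidation the more substituted C11 migrates in preference to the C1 methylene and does so with retention, which turns the C2–C11 bond into the 11α C–O bond and C2 into the lactone carbonyl at a stage where no alkene is present.

Step 19
Reactants: 23 δ-lactone diol
Product: 24 bromo lactone
Conditions: CBr4, PPh3, CH2Cl2, 0 °C
Reagents that add atoms: tetrabromomethane, BrC(Br)(Br)Br
Why: The Appel reaction converts only the primary C12 hydroxyl, since the axial secondary 7α-hydroxyl beside quaternary C8 is too hindered to form or displace a phosphonium ether.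

Step 20
Reactants: 24 bromo lactone
Product: 25 tris(triethylsilyl) bromo lactone
Conditions: Et3SiOTf, 2,6-lutidine, CH2Cl2, −78 → 0 °C
Reagents that add atoms: triethylsilyl trifluoromethanesulfonate, CC[Si](CC)(CC)OS(=O)(=O)C(F)(F)F
Why: Silylation of O7 with the reactive triflate is needed because a free 7-alkoxide would open a retro-aldol path through C7–C8 once the C14 ketone and strong base meet in step 24.

Step 21
Reactants: 25 tris(triethylsilyl) bromo lactone
Product: 26 C14 aldehyde
Conditions: (COCl)2, DMSO, CH2Cl2, −78 → −40 °C; Et3N, −78 °C → rt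
Reagents that add atoms: none
Why: Swern conditions oxidise primary triethylsilyl ethers directly (the activated sulfonium species displaces the silyl group) and leave secondary and tertiary ones alone, so C14 goes from CH2OSiEt3 to CHO in one operation.

Step 22
Reactants: 26 C14 aldehyde; 27 (E)-2-bromobut-2-ene
Product: 29 C14 allylic alcohol, via (Z)-but-2-en-2-yllithium 28 (not isolated)
Conditions: 27, t-BuLi (2 equiv), Et2O, −78 °C; then 26, THF, −78 °C; aq NH4Cl
Reagents that add atoms: none
Why: Halogen–lithium exchange with retention followed by 1,2-addition to the non-enolisable aldehyde, which at −78 °C far outpaces the lactone, the tert-butyl ester and the alkyl bromide, brings in C13 and C15–C17 only now because this alkene would not have survived steps 17 and 18.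

Step 23
Reactants: 29 C14 allylic alcohol
Product: 30 tigloyl ketone
Conditions: Dess–Martin periodinane, NaHCO3, CH2Cl2, 0 °C → rt
Reagents that add atoms: none
Why: The Dess–Martin oxidation of the only free (allylic) hydroxyl gives the (E)-2-methylbut-2-enoyl ketone under neutral conditions that leave the bromide, the lactone and the silyl ethers alone.

Step 24
Reactants: 30 tigloyl ketone
Product: 31 ring C-closed lactone
Conditions: KN(SiMe3)2 (1.1 equiv), THF, −78 → 0 °C
Reagents that add atoms: none
Why: In this intramolecular deconjugative α-alkylation of an extended enolate (6-(enolendo)-exo-tet closure of ring C) γ-deprotonation of the ketone, whose other side is quaternary C8, occurs from the s-cis conformer and gives the dienolate with the planar vinyl arm syn to oxygen and the methyl beside bulky C8, and C13 then attacks C12–Br through a chair in which the group beside C8 (C17) becomes axial (β) and the vinyl group equatorial (α), the attacked face being fixed by the C11 tether.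

Step 25
Reactants: 31 ring C-closed lactone
Product: 33 hydroxy 4-methoxybenzyl ester, via lithium carboxylate 32 (not isolated)
Conditions: LiOH, THF–MeOH–H2O, rt; evaporate; 4-MeOC6H4CH2Cl, Bu4NI, DMF, rt
Reagents that add atoms: lithium hydroxide, [Li+].[OH-]; 4-methoxybenzyl chloride, COc1ccc(CCl)cc1
Why: Saponification opens only the δ-lactone (the tert-butyl ester is too hindered and the ketone has no α-hydrogen), and alkylation of the carboxylate salt without any acidification prevents relactonisation and leaves C11 unchanged.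

Step 26
Reactants: 33 hydroxy 4-methoxybenzyl ester
Product: 34 11-benzoate
Conditions: BzCl, pyridine, DMAP, CH2Cl2, 0 °C → rt
Reagents that add atoms: benzoyl chloride, O=C(Cl)c1ccccc1
Why: DMAP-catalysed acylation of the equatorial 11α-hydroxyl, the only free hydroxyl, with excess acid chloride should outrun attack of that hydroxyl on the C2 ester and proceeds with retention at C11.

Step 27
Reactants: 34 11-benzoate
Product: 35 7,8-diol
Conditions: HF·pyridine, pyridine, THF, 0 °C → rt
Reagents that add atoms: none
Why: Fluoride-driven desilylation in a mildly acidic medium removes both triethylsilyl groups without touching the three esters or provoking retro-aldol cleavage of the β-hydroxy ketone.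

Step 28
Reactants: 35 7,8-diol
Product: 36 7-acetate
Conditions: Ac2O, pyridine, DMAP (cat.), CH2Cl2, rt
Reagents that add atoms: acetic anhydride, CC(=O)OC(C)=O
Why: Selective acylation takes the secondary 7α-hydroxyl and leaves the tertiary 8β-hydroxyl, and their trans-diaxial arrangement rules out acyl migration.

Step 29
Reactants: 36 7-acetate
Product: 37 CNP0315860.1
Conditions: CF3CO2H, anisole, CH2Cl2, 0 °C → rt
Reagents that add atoms: none
Why: Acidolysis by alkyl–oxygen cleavage removes the tert-butyl and 4-methoxybenzyl esters together (anisole traps the benzyl cation), while acetate, benzoate, vinyl group and the α-ketol, whose ionisation the carbonyl disfavours, persist.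

Compound list
1 | (S)-(+)-carvone, (5S)-2-methyl-5-(prop-1-en-2-yl)cyclohex-2-en-1-one | C=C(C)[C@H]1CC=C(C)C(=O)C1 | starting material
2 | trans-6-methylcarvone (major C6 epimer, methyl anti to isopropenyl) | C=C(C)[C@H]1CC=C(C)C(=O)[C@@H]1C | intermediate
3 | 6,6-dimethylcarvone, (5R)-2,6,6-trimethyl-5-(prop-1-en-2-yl)cyclohex-2-en-1-one | C=C(C)[C@H]1CC=C(C)C(=O)C1(C)C | intermediate
4 | (1R,5R)-2,6,6-trimethyl-5-(prop-1-en-2-yl)cyclohex-2-en-1-ol (OH cis to isopropenyl) | C=C(C)[C@H]1CC=C(C)[C@@H](O)C1(C)C | intermediate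
5 | (1R,5R)-2,4,4-trimethyl-5-(prop-1-en-2-yl)cyclohex-2-en-1-ol (OH cis to isopropenyl; carbinol carbon = C7) | C=C(C)[C@H]1C[C@@H](O)C(C)=CC1(C)C | intermediate
6 | 2,3-epoxide of 5, oxirane on the face of the hydroxyl group | C=C(C)[C@H]1C[C@@H](O)[C@@]2(C)O[C@H]2C1(C)C | intermediate
7 | 4-methoxybenzyl ether of 6 | C=C(C)[C@H]1C[C@@H](OCc3ccc(OC)cc3)[C@@]2(C)O[C@H]2C1(C)C | intermediate
8 | (3R,5R)-5-[(4-methoxybenzyl)oxy]-2,2-dimethyl-6-oxo-3-(prop-1-en-2-yl)heptanal | C=C(C)[C@H](C(C)(C)C=O)C[C@@H](OCc1ccc(OC)cc1)C(C)=O | intermediate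
9 | (3R,5R)-5-[(4-methoxybenzyl)oxy]-2,2-dimethyl-6-oxo-3-(prop-1-en-2-yl)heptanoic acid | C=C(C)[C@H](C(C)(C)C(=O)O)C[C@@H](OCc1ccc(OC)cc1)C(C)=O | intermediate
10 | tert-butyl ester of 9 | C=C(C)[C@H](C(C)(C)C(=O)OC(C)(C)C)C[C@@H](OCc1ccc(OC)cc1)C(C)=O | intermediate
11 | tert-butyl (3R,5R)-5-[(4-methoxybenzyl)oxy]-2,2-dimethyl-3-(prop-1-en-2-yl)-6-[(triethylsilyl)oxy]hept-6-enoate | C=C(C)[C@H](C(C)(C)C(=O)OC(C)(C)C)C[C@@H](OCc1ccc(OC)cc1)C(=C)O[Si](CC)(CC)CC | intermediate
12 | tert-butyl (3R,5R)-5-[(4-methoxybenzyl)oxy]-2,2-dimethyl-6-oxo-3-(prop-1-en-2-yl)-7-[(triethylsilyl)oxy]heptanoate | C=C(C)[C@H](C(C)(C)C(=O)OC(C)(C)C)C[C@@H](OCc1ccc(OC)cc1)C(=O)CO[Si](CC)(CC)CC | intermediate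
13 | propargyl alcohol | C#CCO | starting material
14 | 4-methoxybenzyl propargyl ether | C#CCOCc1ccc(OC)cc1 | intermediate
15 | {3-[(4-methoxybenzyl)oxy]prop-1-yn-1-yl}magnesium bromide | Br[Mg]C#CCOCc1ccc(OC)cc1 | intermediate
16 | tert-butyl (3R,5R,6S)-6-hydroxy-5,9-bis[(4-methoxybenzyl)oxy]-2,2-dimethyl-3-(prop-1-en-2-yl)-6-{[(triethylsilyl)oxy]methyl}non-7-ynoate (O7/O8 syn along C6–C7–C8–C9) | C=C(C)[C@H](C(C)(C)C(=O)OC(C)(C)C)C[C@@H](OCc1ccc(OC)cc1)[C@](O)(C#CCOCc1ccc(OC)cc1)CO[Si](CC)(CC)CC | intermediate
17 | O8-triethylsilyl ether of 16, the acyclic 1,7-enyne (C10=C1 alkene, C9≡C11 alkyne) | C=C(C)[C@H](C(C)(C)C(=O)OC(C)(C)C)C[C@@H](OCc1ccc(OC)cc1)[C@](O[Si](CC)(CC)CC)(C#CCOCc1ccc(OC)cc1)CO[Si](CC)(CC)CC | intermediate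
18 | Co2(CO)6 complex of the alkyne of 17 (written as its components) | C=C(C)[C@H](C(C)(C)C(=O)OC(C)(C)C)C[C@@H](OCc1ccc(OC)cc1)[C@](O[Si](CC)(CC)CC)(C#CCOCc1ccc(OC)cc1)CO[Si](CC)(CC)CC.[Co].[Co].[C-]#[O+].[C-]#[O+].[C-]#[O+].[C-]#[O+].[C-]#[O+].[C-]#[O+] | intermediate
19 | ring B-fused cyclopentenone: C2 ketone, C9=C11 alkene, quaternary C10 (10β-methyl), 5β-CMe2CO2tBu, 7α-OPMB, 8β-OSiEt3, C14 as CH2OSiEt3, C12 as CH2OPMB | O=C1C[C@@]2(C)[C@H](C(C)(C)C(=O)OC(C)(C)C)C[C@@H](OCc3ccc(OC)cc3)[C@@](O[Si](CC)(CC)CC)(CO[Si](CC)(CC)CC)C2=C1COCc1ccc(OC)cc1 | intermediate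
20 | enone diol: 19 with free 7α-OH and free C12-OH | O=C1C[C@@]2(C)[C@H](C(C)(C)C(=O)OC(C)(C)C)C[C@@H](O)[C@@](O[Si](CC)(CC)CC)(CO[Si](CC)(CC)CC)C2=C1CO | intermediate
21 | saturated ketone with 9α-H and 11α-H (C12 cis to C8) | O=C1C[C@@]2(C)[C@H](C(C)(C)C(=O)OC(C)(C)C)C[C@@H](O)[C@@](O[Si](CC)(CC)CC)(CO[Si](CC)(CC)CC)[C@@H]2[C@@H]1CO | intermediate
22 | trans-hydrindanone diol with 9α-H and 11β-H (C12 trans to C8) | O=C1C[C@@]2(C)[C@H](C(C)(C)C(=O)OC(C)(C)C)C[C@@H](O)[C@@](O[Si](CC)(CC)CC)(CO[Si](CC)(CC)CC)[C@@H]2[C@H]1CO | intermediate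
23 | δ-lactone C2(=O)–O–C11 (11α-O), free 7α-OH and C12-OH | O=C1C[C@@]2(C)[C@H](C(C)(C)C(=O)OC(C)(C)C)C[C@@H](O)[C@@](O[Si](CC)(CC)CC)(CO[Si](CC)(CC)CC)[C@@H]2[C@@H](CO)O1 | intermediate
24 | C12 bromide of 23 | O=C1C[C@@]2(C)[C@H](C(C)(C)C(=O)OC(C)(C)C)C[C@@H](O)[C@@](O[Si](CC)(CC)CC)(CO[Si](CC)(CC)CC)[C@@H]2[C@@H](CBr)O1 | intermediate
25 | O7-triethylsilyl ether of 24 | O=C1C[C@@]2(C)[C@H](C(C)(C)C(=O)OC(C)(C)C)C[C@@H](O[Si](CC)(CC)CC)[C@@](O[Si](CC)(CC)CC)(CO[Si](CC)(CC)CC)[C@@H]2[C@@H](CBr)O1 | intermediate
26 | C14 aldehyde on C8 | O=C1C[C@@]2(C)[C@H](C(C)(C)C(=O)OC(C)(C)C)C[C@@H](O[Si](CC)(CC)CC)[C@@](O[Si](CC)(CC)CC)(C=O)[C@@H]2[C@@H](CBr)O1 | intermediate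
27 | (E)-2-bromobut-2-ene | C/C=C(\C)Br | starting material
28 | (Z)-but-2-en-2-yllithium | C/C=C(\C)[Li] | intermediate
29 | C14 allylic alcohol, (E)-alkene, C14 undefined | O=C1C[C@@]2(C)[C@H](C(C)(C)C(=O)OC(C)(C)C)C[C@@H](O[Si](CC)(CC)CC)[C@@](O[Si](CC)(CC)CC)(C(O)/C(C)=C/C)[C@@H]2[C@@H](CBr)O1 | intermediate
30 | tigloyl ketone, C14(=O)–C13(Me)=C15H–C16H3, (E) | O=C1C[C@@]2(C)[C@H](C(C)(C)C(=O)OC(C)(C)C)C[C@@H](O[Si](CC)(CC)CC)[C@@](O[Si](CC)(CC)CC)(C(=O)/C(C)=C/C)[C@@H]2[C@@H](CBr)O1 | intermediate
31 | ring C-closed lactone: trans-fused rings B and C, 13β-methyl, 13α-vinyl, C14 ketone, δ-lactone C2–O–C11 | C=C[C@@]1(C)C[C@H]2OC(=O)C[C@@]3(C)[C@H](C(C)(C)C(=O)OC(C)(C)C)C[C@@H](O[Si](CC)(CC)CC)[C@@](O[Si](CC)(CC)CC)(C1=O)[C@H]23 | intermediate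
32 | lithium C2 carboxylate with free 11α-OH | C=C[C@@]1(C)C[C@@H](O)[C@@H]2[C@@](C)(CC(=O)[O-])[C@H](C(C)(C)C(=O)OC(C)(C)C)C[C@@H](O[Si](CC)(CC)CC)[C@@]2(O[Si](CC)(CC)CC)C1=O.[Li+] | intermediate
33 | C2 4-methoxybenzyl ester with free 11α-OH | C=C[C@@]1(C)C[C@@H](O)[C@@H]2[C@@](C)(CC(=O)OCc3ccc(OC)cc3)[C@H](C(C)(C)C(=O)OC(C)(C)C)C[C@@H](O[Si](CC)(CC)CC)[C@@]2(O[Si](CC)(CC)CC)C1=O | intermediate
34 | 11α-benzoate of 33 | C=C[C@@]1(C)C[C@@H](OC(=O)c2ccccc2)[C@@H]2[C@@](C)(CC(=O)OCc3ccc(OC)cc3)[C@H](C(C)(C)C(=O)OC(C)(C)C)C[C@@H](O[Si](CC)(CC)CC)[C@@]2(O[Si](CC)(CC)CC)C1=O | intermediate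
35 | 7α,8β-diol | C=C[C@@]1(C)C[C@@H](OC(=O)c2ccccc2)[C@@H]2[C@@](C)(CC(=O)OCc3ccc(OC)cc3)[C@H](C(C)(C)C(=O)OC(C)(C)C)C[C@@H](O)[C@@]2(O)C1=O | intermediate
36 | 7α-acetate diester | C=C[C@@]1(C)C[C@@H](OC(=O)c2ccccc2)[C@@H]2[C@@](C)(CC(=O)OCc3ccc(OC)cc3)[C@H](C(C)(C)C(=O)OC(C)(C)C)C[C@@H](OC(C)=O)[C@@]2(O)C1=O | intermediate
37 | CNP0315860.1 (5R,7R,8R,9S,10S,11R,13R) | C=C[C@@]1(C)C[C@@H](OC(=O)c2ccccc2)[C@@H]2[C@@](C)(CC(=O)O)[C@H](C(C)(C)C(=O)O)C[C@@H](OC(C)=O)[C@@]2(O)C1=O | target

Total step count: 29. Longest linear sequence: 28 steps (1 to 37 through steps 1–11 and 13–29).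

Steps most likely to fail

Step 15. The 1,1-disubstituted alkene may insert too slowly into an alkyne complex that is flanked by the fully substituted C8 and a substituted terminus. The complex could then lose cobalt or decompose before it cyclises.
- The fallback redesigns the substrate. It sets out from 16 and returns at 19.
- 2,2-Dimethoxypropane and camphorsulfonic acid in acetone exchange the primary silyl ether and the tertiary hydroxyl for a spiro-dioxolane, acetonide enyne F1. This ties the two largest groups on C8 back and sharpens the angle compression.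
- Co2(CO)8 gives the dicobalt hexacarbonyl complex F2, which on heating with n-BuSMe should close to the acetonide cyclopentenone F3.
- Aqueous acetic acid releases the C8,C14-diol cyclopentenone F4, and Et3SiOTf with 2,6-lutidine silylates both oxygens to give 19.

Step 17. The tetrasubstituted alkene between two quaternary carbons may fail to bind the catalyst, or hydrogen may add with poor facial selectivity.
- The fallback replaces coordination chemistry by radical hydrogen-atom transfer. It sets out from 19 and returns at 22.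
- Mn(dpm)3, PhSiH3 and t-BuOOH in i-PrOH deliver a hydrogen atom to C9 from the open α face without needing to bind the alkene.
- The α-keto radical at C11 is then reduced, and brief treatment with DBU places C12 trans to C8. This gives the bis-PMB trans-hydrindanone F5.
- DDQ in buffered CH2Cl2 then removes both PMB groups and gives 22.

Step 24. The dienolate may alkylate on oxygen, which closes a six-membered enol ether instead. A mixed dienolate geometry could also erode the selectivity at C13.
- The fallback separates ring closure from the making of the quaternary centre. It sets out from 26 and returns at 31.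
- CH3CH=CHMgBr adds to the aldehyde to give the propenyl carbinol F6, and Dess–Martin oxidation gives the crotonoyl ketone F7.
- KN(SiMe3)2 forms its dienolate, whose less hindered α-carbon should attack C12–Br more readily. This gives the 13-demethyl ring C ketone F8, with the vinyl group equatorial after equilibration.
- A second deprotonation with KN(SiMe3)2 and MeI methylates the cyclic dienolate at C13 by stereoelectronically preferred axial (β) attack and gives 31.

Further compounds
F1 | step 15 | acetonide enyne (O8 and O14 in a 2,2-dimethyl-1,3-dioxolane) | C=C(C)[C@H](C(C)(C)C(=O)OC(C)(C)C)C[C@@H](OCc1ccc(OC)cc1)[C@]1(C#CCOCc2ccc(OC)cc2)COC(C)(C)O1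
F2 | step 15 | dicobalt hexacarbonyl complex of F1 (written as its components) | C=C(C)[C@H](C(C)(C)C(=O)OC(C)(C)C)C[C@@H](OCc1ccc(OC)cc1)[C@]1(C#CCOCc2ccc(OC)cc2)COC(C)(C)O1.[Co].[Co].[C-]#[O+].[C-]#[O+].[C-]#[O+].[C-]#[O+].[C-]#[O+].[C-]#[O+]
F3 | step 15 | acetonide cyclopentenone | O=C1C[C@@]2(C)[C@H](C(C)(C)C(=O)OC(C)(C)C)C[C@@H](OCc3ccc(OC)cc3)[C@@]3(COC(C)(C)O3)C2=C1COCc1ccc(OC)cc1
F4 | step 15 | C8,C14-diol cyclopentenone | O=C1C[C@@]2(C)[C@H](C(C)(C)C(=O)OC(C)(C)C)C[C@@H](OCc3ccc(OC)cc3)[C@@](O)(CO)C2=C1COCc1ccc(OC)cc1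
F5 | step 17 | bis-PMB trans-hydrindanone (9α-H, 11β-H) | O=C1C[C@@]2(C)[C@H](C(C)(C)C(=O)OC(C)(C)C)C[C@@H](OCc3ccc(OC)cc3)[C@@](O[Si](CC)(CC)CC)(CO[Si](CC)(CC)CC)[C@@H]2[C@H]1COCc1ccc(OC)cc1
F6 | step 24 | propenyl carbinol (C14 undefined) | O=C1C[C@@]2(C)[C@H](C(C)(C)C(=O)OC(C)(C)C)C[C@@H](O[Si](CC)(CC)CC)[C@@](O[Si](CC)(CC)CC)(C(O)/C=C/C)[C@@H]2[C@@H](CBr)O1
F7 | step 24 | crotonoyl ketone | O=C1C[C@@]2(C)[C@H](C(C)(C)C(=O)OC(C)(C)C)C[C@@H](O[Si](CC)(CC)CC)[C@@](O[Si](CC)(CC)CC)(C(=O)/C=C/C)[C@@H]2[C@@H](CBr)O1
F8 | step 24 | 13-demethyl ring C ketone (13α-vinyl, 13β-H) | C=C[C@H]1C[C@H]2OC(=O)C[C@@]3(C)[C@H](C(C)(C)C(=O)OC(C)(C)C)C[C@@H](O[Si](CC)(CC)CC)[C@@](O[Si](CC)(CC)CC)(C1=O)[C@H]23
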